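**Retrosynthetic overview**
- Herboxidiene (22) ← C18-OH-directed epoxidation of the 14,15-alkene of seco-acid 21 (last step).
- 21 ← Suzuki union at C9–C10 of vinyl iodide 12 (C10–C19) with oxane vinylboronate 20 (C1–C9).
- 12 ← acid 9 ← Ireland–Claisen [3,3] rearrangement of propionate 8. This key step forms C12–C13, transfers the C15 stereocentre to C12 and sets the 14E alkene.
- 8 ← (R)-lactate-derived ketone 4 + methacrolein by anti-aldol, then Evans–Tishchenko reduction, which installs the propionate and C17.
- 20 ← 2-acetyl oxane 19 ← oxa-Michael closure and equilibration, with C3 and C7 set thermodynamically from the purchased C6 centre of 13. Ring order: oxane (step 15), then epoxide (step 18).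

Assumption: methyl (R)-lactate and Roche-ester-derived (R)-3-bromo-2-methylpropan-1-ol are taken as inexpensive commercial chiral-pool materials. Herboxidiene numbering (C1 = CO2H … C19) is used in the explanations.

**East fragment (C10–C19)**

Step 1
Reactants: 1, methyl (R)-lactate
Product: 2, (2R)-2-hydroxy-N-methoxy-N-methylpropanamide
Conditions: MeNH(OMe)·HCl, i-PrMgCl, THF, −20 → 0 °C
Reagents that add atoms: N,O-dimethylhydroxylamine hydrochloride, CNOC.Cl
Why: Magnesium-amide aminolysis of the ester gives the Weinreb amide without touching the lactate stereocentre (C18).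

Step 2
Reactants: 2
Product: 3, (2R)-2-hydroxypentan-3-one
Conditions: EtMgBr (3 equiv), THF, 0 °C → rt; NH4Cl
Reagents that add atoms: ethylmagnesium bromide, CC[Mg]Br
Why: Grignard addition to the Weinreb amide stops at the ketone through the stable chelate, and the magnesium alkoxide suppresses α-epimerisation.

Step 3
Reactants: 3
Product: 4, (2R)-3-oxopentan-2-yl benzoate
Conditions: Bz2O, DMAP, i-Pr2NEt, CH2Cl2, rt
Reagents that add atoms: benzoic anhydride, O=C(OC(=O)c1ccccc1)c1ccccc1
Why: DMAP-catalysed O-acylation installs the benzoate that directs the facial selectivity of the next aldol.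

Step 4
Reactants: 4; 5, methacrolein
Product: 6, (2R,4S,5R)-5-hydroxy-4,6-dimethyl-3-oxohept-6-en-2-yl benzoate
Conditions: (c-Hex)2BCl, Me2NEt, Et2O, −78 → 0 °C; 5, −78 → −20 °C; H2O2, MeOH, pH 7 buffer
Reagents that add atoms: methacrolein (5), CC(=C)C=O
Why: Paterson boron anti-aldol: the E-enol borinate reacts through a chair transition state on the face chosen by the α′-benzoate stereocentre, giving the 16-Me/18-OBz syn, 15,16-anti adduct (dr about 95:5).

Step 5
Reactants: 6
Product: 7, (2R,3R,4R,5R)-3-hydroxy-4,6-dimethyl-5-(propanoyloxy)hept-6-en-2-yl benzoate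
Conditions: SmI2 (30 mol %), EtCHO (6 equiv), THF, −10 °C
Reagents that add atoms: propanal, CCC=O
Why: Evans–Tishchenko reduction: the samarium-bound hemiacetal of the C15-OH delivers hydride intramolecularly to C17, giving the 1,3-anti alcohol (17R) and leaving C15 as the propionate needed for the rearrangement.

Step 6
Reactants: 7
Product: 8, (2R,3R,4S,5R)-3-methoxy-4,6-dimethyl-5-(propanoyloxy)hept-6-en-2-yl benzoate
Conditions: Me3OBF4, Proton Sponge, CH2Cl2, 0 °C → rt
Reagents that add atoms: trimethyloxonium tetrafluoroborate, C[O+](C)C.F[B-](F)(F)F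
Why: O-methylation (SN2 at methyl) of the hindered C17-OH under non-nucleophilic base avoids acyl migration of either ester.

Step 7
Reactants: 8
Product: 9, (2S,4E,6S,7R,8R)-8-(benzoyloxy)-7-methoxy-2,4,6-trimethylnon-4-enoic acid
Conditions: LDA, THF, −78 °C, TMSCl/Et3N in situ; −78 °C → rt, then 50 °C; 1 M HCl
Reagents that add atoms: none
Why: Ireland–Claisen [3,3] rearrangement: the kinetic silyl ketene acetal (methyl cis to the allylic oxygen) reacts through a chair with the C16 chain equatorial, so the 15R centre gives 12S and the 14E alkene (dr limited by ketene acetal geometry, about 9:1).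

Step 8
Reactants: 9
Product: 10, (2S,4E,6S,7R,8R)-7-methoxy-2,4,6-trimethylnon-4-ene-1,8-diol
Conditions: LiAlH4, THF, 0 °C → rt
Reagents that add atoms: none
Why: Hydride reduction takes the acid to the primary alcohol and cleaves the benzoate in the same operation; the isolated trisubstituted alkene is inert.

Step 9
Reactants: 10
Product: 11, (2S,4E,6S,7R,8R)-8-hydroxy-7-methoxy-2,4,6-trimethylnon-4-enal
Conditions: TEMPO (10 mol %), PhI(OAc)2, CH2Cl2, rt
Reagents that add atoms: none
Why: Oxoammonium oxidation is selective for the primary over the secondary alcohol and is non-basic, so C12 does not epimerise.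

Step 10
Reactants: 11
Product: 12, (2R,3R,4S,5E,8S,9E)-10-iodo-3-methoxy-4,6,8-trimethyldeca-5,9-dien-2-ol
Conditions: CrCl2, CHI3, THF–dioxane, 0 °C → rt
Reagents that add atoms: iodoform, IC(I)I
Why: Takai olefination with the gem-dichromium species gives the E-vinyl iodide (C10) from the α-branched aldehyde and tolerates the free hydroxyl.

**West fragment (C1–C9)**

Step 11
Reactants: 13, (R)-3-bromo-2-methylpropan-1-ol
Product: 14, (S)-2-methylhex-5-en-1-ol
Conditions: allylMgCl (3 equiv), Li2CuCl4 (5 mol %), THF, −30 °C → rt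
Reagents that add atoms: allylmagnesium chloride, C=CC[Mg]Cl
Why: Copper-catalysed Kochi sp3–sp3 coupling at the primary bromide, with the alcohol masked in situ as its alkoxide; the C6 stereocentre is not involved (the descriptor changes only through priorities).

Step 12
Reactants: 14
Product: 15, (S)-2-methylhex-5-enal
Conditions: (COCl)2, DMSO, CH2Cl2, −78 °C; i-Pr2NEt; used cold and crude
Reagents that add atoms: none
Why: Swern oxidation at low temperature with a hindered base keeps the α-methyl stereocentre intact.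

Step 13
Reactants: 15
Product: 16, (4S)-3-hydroxy-4-methyloct-7-en-2-one (mixture of C3 epimers, i.e. herboxidiene C7)
Conditions: CH2=C(OEt)Li (ethyl vinyl ether, t-BuLi), THF, −78 °C; then 1 M HCl, THF, 0 °C
Reagents that add atoms: ethyl vinyl ether, C=COCC; water, O
Why: 1,2-addition of an acetyl-anion equivalent followed by enol-ether hydrolysis gives the acyloin; the new carbinol configuration is irrelevant because it is equilibrated in step 15.

Step 14
Reactants: 16; 17, methyl acrylate
Product: 18, methyl (2E,6S)-7-hydroxy-6-methyl-8-oxonon-2-enoate (C7 epimers)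
Conditions: Hoveyda–Grubbs II (3 mol %), 17 (5 equiv), CH2Cl2, 40 °C
Reagents that add atoms: methyl acrylate (17), C=CC(=O)OC
Why: Cross-metathesis of a type I terminal alkene with an acrylate is selective for the E-enoate.

Step 15
Reactants: 18
Product: 19, methyl 2-[(2R,5S,6S)-6-acetyl-5-methyloxan-2-yl]acetate
Conditions: KOt-Bu (0.3 equiv), THF, −20 °C → rt, to constant isomer ratio
Reagents that add atoms: none
Why: A 6-exo oxa-Michael addition closes the oxane, then C7 (via the ketone enolate) and C3 (via retro-oxa-Michael/Michael) equilibrate to the all-equatorial isomer dictated by the fixed C6 methyl (estimated ≥10:1).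

Step 16
Reactants: 19
Product: 20, methyl 2-[(2R,5S,6S)-5-methyl-6-[(1E)-1-(4,4,5,5-tetramethyl-1,3,2-dioxaborolan-2-yl)prop-1-en-2-yl]oxan-2-yl]acetate
Conditions: CH2(Bpin)2, LiTMP, THF, 0 °C; then 19, −78 °C → rt
Reagents that add atoms: bis(pinacolato)borylmethane, CC1(C)OB(CB2OC(C)(C)C(C)(C)O2)OC1(C)C
Why: Boron–Wittig olefination: LiCH(Bpin)2 adds to the ketone in preference to the ester, and syn B–O elimination places the remaining Bpin trans to the bulky oxanyl group, giving the E-trisubstituted alkene.

**Union and endgame**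

Step 17
Reactants: 12; 20
Product: 21, 2-[(2R,5S,6S)-6-[(2E,4E,6S,8E,10S,11R,12R)-12-hydroxy-11-methoxy-6,8,10-trimethyltrideca-2,4,8-trien-2-yl]-5-methyloxan-2-yl]acetic acid
Conditions: Pd(dppf)Cl2 (5 mol %), aq LiOH (6 equiv), THF, rt; then 45 °C (one pot)
Reagents that add atoms: lithium hydroxide, [Li+].[OH-]
Why: Suzuki–Miyaura sp2–sp2 coupling forms C9–C10 with retention of both alkene geometries, and the excess hydroxide then saponifies the methyl ester.

Step 18
Reactants: 21
Product: 22, herboxidiene
Conditions: VO(acac)2 (10 mol %), t-BuOOH, CH2Cl2, −20 °C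
Reagents that add atoms: tert-butyl hydroperoxide, CC(C)(C)OO
Why: Hydroxyl-directed vanadium epoxidation: the C18-OH-bound peroxovanadium delivers oxygen to one face of the bishomoallylic 14,15-alkene, giving the (14R,15R)-epoxide and leaving the diene untouched.

**Compound list**
1 | methyl (R)-lactate | C[C@@H](O)C(=O)OC | starting material
2 | (2R)-2-hydroxy-N-methoxy-N-methylpropanamide | C[C@@H](O)C(=O)N(C)OC | intermediate
3 | (2R)-2-hydroxypentan-3-one | C[C@@H](O)C(=O)CC | intermediate
4 | (2R)-3-oxopentan-2-yl benzoate | C[C@@H](OC(=O)c1ccccc1)C(=O)CC | intermediate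
5 | methacrolein | CC(=C)C=O | starting material
6 | (2R,4S,5R)-5-hydroxy-4,6-dimethyl-3-oxohept-6-en-2-yl benzoate | C[C@@H](OC(=O)c1ccccc1)C(=O)[C@@H](C)[C@@H](O)C(C)=C | intermediate
7 | (2R,3R,4R,5R)-3-hydroxy-4,6-dimethyl-5-(propanoyloxy)hept-6-en-2-yl benzoate | C[C@@H](OC(=O)c1ccccc1)[C@H](O)[C@@H](C)[C@@H](OC(=O)CC)C(C)=C | intermediate
8 | (2R,3R,4S,5R)-3-methoxy-4,6-dimethyl-5-(propanoyloxy)hept-6-en-2-yl benzoate | C[C@@H](OC(=O)c1ccccc1)[C@H](OC)[C@@H](C)[C@@H](OC(=O)CC)C(C)=C | intermediate
9 | (2S,4E,6S,7R,8R)-8-(benzoyloxy)-7-methoxy-2,4,6-trimethylnon-4-enoic acid | C[C@@H](OC(=O)c1ccccc1)[C@H](OC)[C@@H](C)/C=C(\C)C[C@H](C)C(=O)O | intermediate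
10 | (2S,4E,6S,7R,8R)-7-methoxy-2,4,6-trimethylnon-4-ene-1,8-diol | C[C@@H](O)[C@H](OC)[C@@H](C)/C=C(\C)C[C@H](C)CO | intermediate
11 | (2S,4E,6S,7R,8R)-8-hydroxy-7-methoxy-2,4,6-trimethylnon-4-enal | C[C@@H](O)[C@H](OC)[C@@H](C)/C=C(\C)C[C@H](C)C=O | intermediate
12 | (2R,3R,4S,5E,8S,9E)-10-iodo-3-methoxy-4,6,8-trimethyldeca-5,9-dien-2-ol | C[C@@H](O)[C@H](OC)[C@@H](C)/C=C(\C)C[C@H](C)/C=C/I | intermediate
13 | (R)-3-bromo-2-methylpropan-1-ol | OC[C@@H](C)CBr | starting material
14 | (S)-2-methylhex-5-en-1-ol | OC[C@@H](C)CCC=C | intermediate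
15 | (S)-2-methylhex-5-enal | O=C[C@@H](C)CCC=C | intermediate
16 | (4S)-3-hydroxy-4-methyloct-7-en-2-one (C3 epimers) | CC(=O)C(O)[C@@H](C)CCC=C | intermediate
17 | methyl acrylate | C=CC(=O)OC | starting material
18 | methyl (2E,6S)-7-hydroxy-6-methyl-8-oxonon-2-enoate (C7 epimers) | CC(=O)C(O)[C@@H](C)CC/C=C/C(=O)OC | intermediate
19 | methyl 2-[(2R,5S,6S)-6-acetyl-5-methyloxan-2-yl]acetate | CC(=O)[C@H]1O[C@@H](CC(=O)OC)CC[C@@H]1C | intermediate
20 | methyl 2-[(2R,5S,6S)-5-methyl-6-[(1E)-1-(pinacolboryl)prop-1-en-2-yl]oxan-2-yl]acetate | C/C(=C\B1OC(C)(C)C(C)(C)O1)[C@H]1O[C@@H](CC(=O)OC)CC[C@@H]1C | intermediate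
21 | 14,15-desepoxy-herboxidiene (seco-acid named in step 17) | C[C@@H](O)[C@H](OC)[C@@H](C)/C=C(\C)C[C@H](C)/C=C/C=C(\C)[C@H]1O[C@@H](CC(=O)O)CC[C@@H]1C | intermediate
22 | herboxidiene | CO[C@H]([C@@H](C)[C@H]1O[C@]1(C)C[C@H](C)/C=C/C=C(\C)[C@H]1O[C@@H](CC(=O)O)CC[C@@H]1C)[C@@H](C)O | target

**Totals**
Total steps: 18. Longest linear sequence: 12 (steps 1–10, 17, 18); the west branch is 6 steps (11–16).

**Three steps most likely to fail**
1. Step 5 (Evans–Tishchenko beside an α′-benzoate). Risks are benzoate or propionate migration and SmI2-mediated C–O cleavage. Fallback: Me4NBH(OAc)3 directed anti-reduction to the 15,17-anti diol, then regioselective propionylation of the allylic C15-OH (the C17-OH is more hindered and deactivated by the vicinal benzoate).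
2. Step 15 (thermodynamic oxa-Michael and epimerisation). The free acyloin could undergo ene-diol isomerisation before it cyclises, which would erode C6, or the equilibrium ratio could be lower than estimated. Fallback: run the cross-metathesis before the acyl-anion addition and let the C7 alkoxide cyclise onto the enoate while the ketone is still masked as the 1-ethoxyvinyl group; hydrolyse and epimerise only once the ring is locked.
3. Step 16 (boron–Wittig on an enolisable α-alkoxy methyl ketone). Risks are competing enolisation and modest E/Z selectivity. Fallback: change the coupling logic. Use an E-selective HWE of 19 with a Weinreb-amide phosphonate, reduce to the C10 enal, and form C10=C11 by Julia–Kocienski olefination with the phenyltetrazolyl sulfone made from alcohol 10.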